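**Retrosynthetic overview**
1. The (E)-propenal chain is cut at its C=C bond: a two-carbon aldol homologation of the C6 formyl group is the last step.
2. Key disconnection: the C3–aryl bond of the benzodioxane. The trimethoxyphenyl ring (as its bromide) is joined to an anomeric-type C3 radical by nickel/photoredox cross-electrophile coupling, trans to the C2 methyl.
3. The dioxane ring is the only ring made. It is closed before the coupling as a cyclic hemiacetal, by ozonolysis of an (S)-but-3-en-2-yl aryl ether whose aldehyde is trapped by the ortho phenol.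
4. The C2 stereocentre comes from (R)-but-3-en-2-ol by Mitsunobu inversion on 5-hydroxyvanillin; the more acidic phenol gives the regiochemistry.
5. Both benzene rings are bought as para-substituted phenols (p-cresol, 4-bromophenol) and oxygenated by ortho-halogenation and copper-mediated methoxylation.

Assumption: the SMILES is read as the trans-(2S,3S) isomer with an (E)-enal; common reagents, ligands and catalysts are bought.

Step 1
Reactants: 1 4-methylphenol (p-cresol)
Product: 4 3,5-dibromo-4-hydroxybenzaldehyde, via ring-dibrominated cresol 2 (not isolated), via benzal bromide 3 (not isolated)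
Conditions: Br2 (2 equiv), 1,2-dichlorobenzene, 35 °C; Br2 (2 equiv), 155 °C; then H2O, 100 °C
Reagents that add atoms: bromine, BrBr; water, O
Why: Electrophilic aromatic bromination fills both positions ortho to the hydroxyl, the hot second charge of bromine brominates the methyl group by a free-radical chain to the benzal bromide, and water hydrolyses this gem-dibromide to the aldehyde, with no stereocentre involved.

Step 2
Reactants: 4 3,5-dibromo-4-hydroxybenzaldehyde
Product: 5 4-hydroxy-3,5-dimethoxybenzaldehyde (syringaldehyde)
Conditions: NaOMe (4 equiv), CuCl (5 mol %), MeOH/DMF, 115 °C; then aq. HCl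
Reagents that add atoms: sodium methoxide, [Na+].[O-]C
Why: Ullmann-type copper-catalysed methoxylation replaces both bromides, which sit ortho to the phenoxide and are activated by the para formyl group, with no stereocentre involved.

Step 3
Reactants: 5 4-hydroxy-3,5-dimethoxybenzaldehyde
Product: 6 3,4-dihydroxy-5-methoxybenzaldehyde (5-hydroxyvanillin)
Conditions: AlCl3 (1.1 equiv), pyridine (4.4 equiv), CH2Cl2, reflux; then aq. HCl
Reagents that add atoms: none
Why: Chelation-controlled Lewis-acid demethylation, in which aluminium binds the phenoxide and one neighbouring methoxy oxygen, pyridine removes that methyl by SN2, and the resulting aluminium catecholate shields the second methoxy group.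

Step 4
Reactants: 7 4-bromophenol
Product: 8 4-bromo-2,6-diiodophenol
Conditions: I2 (1.1 equiv), 30% aq. H2O2 (2.5 equiv), H2O, 50 °C
Reagents that add atoms: iodine, I-I
Why: Electrophilic aromatic iodination (iodide recycled by H2O2) goes to the two positions ortho to the hydroxyl because the para position is blocked by bromine.

Step 5
Reactants: 8 4-bromo-2,6-diiodophenol
Product: 10 5-bromo-1,2,3-trimethoxybenzene, via sodium 4-bromo-2,6-dimethoxyphenolate 9 (not isolated)
Conditions: NaOMe (5 equiv), CuI (10 mol %), MeOH/DMF, 90 °C; then MeI (6 equiv), 25–40 °C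
Reagents that add atoms: sodium methoxide, [Na+].[O-]C; iodomethane, CI
Why: Ullmann-type copper-catalysed methoxylation is selective for the two C–I bonds (ortho to the phenoxide and far more reactive than the para C–Br bond), and the phenoxide is then O-methylated in the same pot by a Williamson SN2 reaction.

Step 6
Reactants: 6 3,4-dihydroxy-5-methoxybenzaldehyde; 11 (2R)-but-3-en-2-ol (1.2 equiv)
Product: 12 4-[(2S)-but-3-en-2-yloxy]-3-hydroxy-5-methoxybenzaldehyde
Conditions: PPh3 (1.3 equiv), DIAD (1.3 equiv), THF, 0 °C to rt
Reagents that add atoms: none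
Why: Mitsunobu etherification, in which the hydroxyl para to the formyl group is by far the more acidic and is the one alkylated, and SN2 displacement of the activated (R)-alcohol with inversion sets the (S) methyl-bearing stereocentre that becomes C2 of the target.

Step 7
Reactants: 12 4-[(2S)-but-3-en-2-yloxy]-3-hydroxy-5-methoxybenzaldehyde
Product: 15 (2S,3RS)-3-hydroxy-8-methoxy-2-methyl-2,3-dihydro-1,4-benzodioxine-6-carbaldehyde, via secondary ozonide 13 (not isolated), via open-chain aldehyde 14 (not isolated)
Conditions: O3, CH2Cl2, −78 °C (Sudan Red 7B end point); then Me2S, −78 °C to rt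
Reagents that add atoms: ozone, [O-][O+]=O
Why: Criegee ozonolysis of the terminal alkene and reductive work-up give the α-aryloxy aldehyde, which the neighbouring phenol traps at once as the six-membered cyclic hemiacetal (this closes the dioxane ring and shields C2 from enolisation), while the new hemiacetal centre forms as an anomeric mixture that is erased in step 8.

Step 8
Reactants: 15 (2S,3RS)-3-hydroxy-8-methoxy-2-methyl-2,3-dihydro-1,4-benzodioxine-6-carbaldehyde; 10 5-bromo-1,2,3-trimethoxybenzene (1.5 equiv)
Product: 17 (2S,3S)-8-methoxy-2-methyl-3-(3,4,5-trimethoxyphenyl)-2,3-dihydro-1,4-benzodioxine-6-carbaldehyde, via anomeric bromide 16 (not isolated)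
Conditions: (COBr)2 (1.2 equiv), DMF (5 mol %), CH2Cl2, 0 °C, evaporate; then 10, NiCl2·glyme (10 mol %), 4,4′-di-tert-butyl-2,2′-bipyridine (dtbbpy, 12 mol %), [Ir{dF(CF3)ppy}2(dtbbpy)]PF6 (1 mol %), (Me3Si)3SiH (1.2 equiv), Na2CO3 (2 equiv), DME, 450 nm LEDs, rt
Reagents that add atoms: none
Why: Vilsmeier-type bromination of the hemiacetal is followed by silyl-radical-mediated nickel/photoredox cross-electrophile coupling (the reaction type used for radical C-aryl glycosylation of glycosyl bromides), in which the silyl radical abstracts bromine from 16, the planar α-oxy C3 radical is captured by the aryl–nickel species formed from 10 and zerovalent nickel, and reductive elimination from trivalent nickel forms the C3–aryl bond on the face opposite the C2 methyl, so both anomers converge on the trans (2S,3S) product.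

Step 9
Reactants: 17 (2S,3S)-8-methoxy-2-methyl-3-(3,4,5-trimethoxyphenyl)-2,3-dihydro-1,4-benzodioxine-6-carbaldehyde; 18 ethenyl acetate (vinyl acetate, 2.5 equiv)
Product: 21 (2E)-3-[(2S,3S)-8-methoxy-2-methyl-3-(3,4,5-trimethoxyphenyl)-2,3-dihydro-1,4-benzodioxin-6-yl]prop-2-enal (CNP0258373.1), via barium ethenolate 19 (not isolated), via aldol adduct 20 (not isolated)
Conditions: Ba(OH)2 (1.5 equiv), THF, 65 °C
Reagents that add atoms: none
Why: Crossed aldol (Claisen–Schmidt) condensation, in which hydroxide cleaves vinyl acetate to the acetaldehyde enolate that adds to the non-enolisable aryl aldehyde, and E1cB dehydration gives the conjugated (E)-enal as the thermodynamic alkene without touching the ring stereocentres.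

**Compound list**
1 | 4-methylphenol (p-cresol) | Cc1ccc(O)cc1 | starting material
2 | 2,6-dibromo-4-methylphenol | Cc1cc(Br)c(O)c(Br)c1 | intermediate
3 | 2,6-dibromo-4-(dibromomethyl)phenol | BrC(Br)c1cc(Br)c(O)c(Br)c1 | intermediate
4 | 3,5-dibromo-4-hydroxybenzaldehyde | O=Cc1cc(Br)c(O)c(Br)c1 | intermediate
5 | 4-hydroxy-3,5-dimethoxybenzaldehyde (syringaldehyde) | COc1cc(C=O)cc(OC)c1O | intermediate
6 | 3,4-dihydroxy-5-methoxybenzaldehyde (5-hydroxyvanillin) | COc1cc(C=O)cc(O)c1O | intermediate
7 | 4-bromophenol | Oc1ccc(Br)cc1 | starting material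
8 | 4-bromo-2,6-diiodophenol | Oc1c(I)cc(Br)cc1I | intermediate
9 | sodium 4-bromo-2,6-dimethoxyphenolate | COc1cc(Br)cc(OC)c1[O-].[Na+] | intermediate
10 | 5-bromo-1,2,3-trimethoxybenzene | COc1cc(Br)cc(OC)c1OC | intermediate
11 | (2R)-but-3-en-2-ol | C[C@@H](O)C=C | starting material
12 | 4-[(2S)-but-3-en-2-yloxy]-3-hydroxy-5-methoxybenzaldehyde | COc1cc(C=O)cc(O)c1O[C@H](C=C)C | intermediate
13 | 3-hydroxy-5-methoxy-4-{(1S)-1-[(3RS)-1,2,4-trioxolan-3-yl]ethoxy}benzaldehyde (secondary ozonide) | COc1cc(C=O)cc(O)c1O[C@H](C1OCOO1)C | intermediate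
14 | 3-hydroxy-5-methoxy-4-{[(2S)-1-oxopropan-2-yl]oxy}benzaldehyde | COc1cc(C=O)cc(O)c1O[C@H](C=O)C | intermediate
15 | (2S,3RS)-3-hydroxy-8-methoxy-2-methyl-2,3-dihydro-1,4-benzodioxine-6-carbaldehyde | OC1Oc2cc(C=O)cc(OC)c2O[C@H]1C | intermediate
16 | (2S,3RS)-3-bromo-8-methoxy-2-methyl-2,3-dihydro-1,4-benzodioxine-6-carbaldehyde | BrC1Oc2cc(C=O)cc(OC)c2O[C@H]1C | intermediate
17 | (2S,3S)-8-methoxy-2-methyl-3-(3,4,5-trimethoxyphenyl)-2,3-dihydro-1,4-benzodioxine-6-carbaldehyde | COc1cc([C@@H]2Oc3cc(C=O)cc(OC)c3O[C@H]2C)cc(OC)c1OC | intermediate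
18 | ethenyl acetate (vinyl acetate) | CC(=O)OC=C | starting material
19 | barium ethenolate (acetaldehyde enolate) | [Ba+2].[O-]C=C.[O-]C=C | intermediate
20 | (3RS)-3-hydroxy-3-[(2S,3S)-8-methoxy-2-methyl-3-(3,4,5-trimethoxyphenyl)-2,3-dihydro-1,4-benzodioxin-6-yl]propanal | COc1cc([C@@H]2Oc3cc(C(O)CC=O)cc(OC)c3O[C@H]2C)cc(OC)c1OC | intermediate
21 | (2E)-3-[(2S,3S)-8-methoxy-2-methyl-3-(3,4,5-trimethoxyphenyl)-2,3-dihydro-1,4-benzodioxin-6-yl]prop-2-enal | COc1cc([C@@H]2Oc3cc(/C=C/C=O)cc(OC)c3O[C@H]2C)cc(OC)c1OC | target

**Totals**
Total step count: 9.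
Longest linear sequence: 7 steps (steps 1, 2, 3, 6, 7, 8, 9; from 1 to 21). Steps 4 and 5 make the coupling partner 10 in a side branch.

**Three steps most likely to fail**

Step 8 is the riskiest. The anomeric bromide 16 can lose HBr to the achiral 2-methyl-1,4-benzodioxine, which would erode C2. It can also be reduced by the silane, or the aryloxy group can be expelled from the organonickel intermediate. The trans:cis ratio is untested on this ring, and some abstraction of the aldehyde hydrogen is possible. The fallback is a polar, two-electron C-arylation through the oxocarbenium ion; it sets out from 15 and 10 and comes back at 17. Hemiacetal 15 is acetylated (Ac2O, pyridine) to (2S,3RS)-6-formyl-8-methoxy-2-methyl-2,3-dihydro-1,4-benzodioxin-3-yl acetate F1. Bromide 10 is converted with Mg in THF into (3,4,5-trimethoxyphenyl)magnesium bromide F2, quenched with B(OMe)3 to dimethyl (3,4,5-trimethoxyphenyl)boronate F3, and treated with aqueous KHF2 to give potassium trifluoro(3,4,5-trimethoxyphenyl)borate F4. BF3·OEt2 in CH2Cl2/MeCN at −40 to 0 °C then ionises F1, and the aryldifluoroborane formed from F4 delivers its aryl group to the oxocarbenium carbon anti to the C2 methyl, giving 17.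

Step 6 is the second risk. The reacting hydroxyl is flanked on both sides, so the Mitsunobu reaction may be slow, and some alkylation of the other hydroxyl or SN2′ attack would give isomers. The fallback sets the stereocentre by catalysis instead of by inversion, using palladium-catalysed asymmetric allylic etherification; it sets out from 6 and comes back at 12. Commercial (E)-but-2-en-1-ol is treated with methyl chloroformate and pyridine to give (E)-but-2-en-1-yl methyl carbonate F5. This carbonate, 6, Pd2(dba)3·CHCl3 and the enantiomer of the Trost DACH-phenyl ligand that gives the (S)-ether (CH2Cl2, rt) alkylate the more acidic phenoxide at the substituted allyl terminus, giving the branched ether 12. Which ligand enantiomer is needed must be checked on a model phenol.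

Step 5 is the third risk. Partial exchange of the para bromide, or reductive loss of iodine, would give arenes that are hard to separate from 10. The fallback installs the two flanking oxygens by formylation and Dakin oxidation instead of halogen exchange; it sets out from 7 and comes back at 10. 4-Bromophenol 7 undergoes double Duff formylation (hexamethylenetetramine, CF3CO2H, reflux; then aq. HCl) to 5-bromo-2-hydroxybenzene-1,3-dicarbaldehyde F6. Double Dakin oxidation (H2O2, NaOH, then acid) gives 5-bromobenzene-1,2,3-triol F7, and exhaustive O-methylation (MeI, K2CO3, acetone, under N2) gives 10.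

Further compounds
F1 | step 8 | (2S,3RS)-6-formyl-8-methoxy-2-methyl-2,3-dihydro-1,4-benzodioxin-3-yl acetate | CC(=O)OC1Oc2cc(C=O)cc(OC)c2O[C@H]1C
F2 | step 8 | (3,4,5-trimethoxyphenyl)magnesium bromide | COc1cc([Mg]Br)cc(OC)c1OC
F3 | step 8 | dimethyl (3,4,5-trimethoxyphenyl)boronate | COB(OC)c1cc(OC)c(OC)c(OC)c1
F4 | step 8 | potassium trifluoro(3,4,5-trimethoxyphenyl)borate | [K+].F[B-](F)(F)c1cc(OC)c(OC)c(OC)c1
F5 | step 6 | (E)-but-2-en-1-yl methyl carbonate | C/C=C/COC(=O)OC
F6 | step 5 | 5-bromo-2-hydroxybenzene-1,3-dicarbaldehyde | O=Cc1cc(Br)cc(C=O)c1O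
F7 | step 5 | 5-bromobenzene-1,2,3-triol | Oc1cc(Br)cc(O)c1O
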